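(The numbers stand for no real mixture; the flask was simulated.)

**A ratio.** I began from one ratio, the rate at which free catalyst destroys target over the rate at which it captures substrate, since the recipe for the next run hangs on it.

in all of them: free catalyst 61 mM
- Friday's: substrate 0.32 M; coupling partner 0.384 M; time 5.0 d; a closed flask charged with all of it at once and left for 5.0 d
- Sunday's: substrate 0.32 M; coupling partner 0.384 M; one stirred flow tank at steady state, fed with the mixture as stated, mean residence time 5.0 d
- Thursday's: substrate 0.32 M (fed, over 4.00 d); coupling partner 0.384 M; time 5.0 d; a stirred flask in which substrate is dosed at a steady rate over 4.00 d without added volume, worked up at 5.0 d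
- Saturday's: substrate 0.32 M; coupling partner 0.384 M (fed, over 4.00 d); time 5.0 d; a stirred flask in which coupling partner is dosed at a steady rate over 4.00 d without added volume, worked up at 5.0 d

    substrate + free catalyst → catalyst intermediate A (k1 = 3.9 × 10⁻⁴ /M/s)
    coupling partner + catalyst intermediate A → catalyst intermediate B (k2 = 2.0 × 10⁻⁴ /M/s)
    catalyst intermediate B → free catalyst + target (k3 = 1.2 × 10⁻⁴ /s)
    free catalyst + target → free catalyst + over-reaction product (k4 = 1.2 × 10⁻⁴ /M/s)
    target ⇌ isomer of the product (K5 = 0.13, k5 = 5.9 × 10⁻⁵ /s)

- the stated concentrations are those of everything mixed, before any reaction; amounts are the same in each set-up
- the feed brings no volume worth counting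
- run time (Friday's): 5.0 d

- the set-up with the highest amount of target at the outlet or at the end, in percent of the substrate put in ("none" if the first two lie within 2 percentage points) (Friday's / Sunday's / Thursday's / Saturday's / none)
- amount of target at the outlet or at the end, in percent of the substrate put in, Friday's
- amount of target at the outlet or at the end, in percent of the substrate put in, Sunday's
- amount of target at the outlet or at the end, in percent of the substrate put in, Thursday's
- amount of target at the outlet or at the end, in percent of the substrate put in, Saturday's

**The reckoning.** Free catalyst stands in both rates, so it cancels from their ratio, and coupling partner does not appear in it. Target (P) and its isomer (E) equilibrate with a half-life of 0.375 h, far shorter than the run, so I counted them as one pool. I also counted each captured substrate as pool at once, ignoring what sits on the catalyst.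

With A the substrate, the ratio is then R = σ(P+E)/A. Here σ, the selectivity factor, is the destruction constant over the capture constant, divided by one plus the isomer equilibrium constant: 0.272. The pool grows while R stands below 1 and falls above it.

With all substrate in from the start, x being the fraction left, the pool follows (x^σ − x)/(1 − σ). It peaks at x = 16.7%, which puts target at 54.4% at most.

I took Friday's and Saturday's flasks to lie on this curve, with dosing coupling partner changing the pace along it. Thursday's dosing holds substrate low, which raises R at a given conversion. In Friday's flask, target has a half-life of 1.1 d by destruction alone, short against the 5.0 d run, so overshooting the peak costs dearly.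

On this reckoning of my own I would have charged Saturday's recipe.

**The forecast.** It gave 26% for Friday's, 28% for Sunday's, 27% for Thursday's and 33% for Saturday's, with Saturday's best: “Dosing the coupling partner keeps catalyst parked as intermediate A and so protects the target best”.

**The flasks.** The simulation gave 26.0% for Friday's, 26.4% for Sunday's, 39.3% for Thursday's and 47.3% for Saturday's, so Saturday's came first. In Saturday's flask, R read 0.930 at 4.00 d, with target at 50.0%, and 2.84 at 5.00 d, with target at 47.3%. In the neighbour of Saturday's flask with 0.024 M of free catalyst, R read 0.337 at 5.00 d, with target at 43.3%.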